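**Retrosynthetic overview**
- C–O disconnection (last step): the target comes from tyrosol and ethyl dotriacontanoate by acyl transfer to the primary hydroxyl only, so the phenol is never protected.
- C2–C3 disconnection (key step): ethyl dotriacontanoate comes from a triacontyl nucleophile (as its 9-BBN borane) and an acetate α-cation (enolonium) equivalent, ethyl bromoacetate, joined by a boron-ate 1,2-shift.
- The borane comes from 1-bromotriacontane (Mg, then B-methoxy-9-BBN), and the bromide from bulk 1-triacontanol.
- No ring is formed: the only ring, the benzene ring, is bought intact in tyrosol.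

Assumption: the acyl chain is read as 32 carbons (dotriacontanoyl, target C40H72O3); the molecule has no stereocentre and is achiral, so there is no enantiomer to control.

**Route**

Step 1
Reactants: 1 1-triacontanol
Product: 2 1-bromotriacontane
Conditions: 48% aq HBr (5 equiv), conc. H2SO4 (1 equiv), 115 °C (melt), 10 h; recrystallise from acetone
Reagents that add atoms: hydrogen bromide, Br
Why: Acid-mediated SN2 bromination of a primary alcohol (the protonated hydroxyl is displaced by bromide), with no competing functional group and no stereocentre.

Step 2
Reactants: 2 1-bromotriacontane; 3 B-methoxy-9-borabicyclo[3.3.1]nonane (B-methoxy-9-BBN); 4 ethyl bromoacetate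
Product: 7 ethyl dotriacontanoate, via triacontylmagnesium bromide 5 (not isolated), via B-triacontyl-9-BBN 6 (not isolated)
Conditions: Mg, cat. I2, THF, 60 °C; then 3, hexane/THF, 0 °C → rt, cannula-filter from MgBr(OMe); then 4 (1.2 equiv), KOtBu (1.2 equiv) in t-BuOH, THF, 0 → 25 °C, under Ar
Reagents that add atoms: none
Why: Brown–Rogić α-alkylation of an α-bromo ester by an organoborane: the potassium enolate of 4 adds to the boron of 6, the primary triacontyl group then shifts 1,2 from the borate to the α-carbon with loss of bromide (so the acetate α-carbon, normally the nucleophilic enolate position, acts as an enolonium equivalent toward a nucleophilic alkyl group), and tert-butanol protonates the resulting boron enolate to give 7, the 9-BBN cage serving as a non-migrating ligand; no stereocentre is formed.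

Step 3
Reactants: 7 ethyl dotriacontanoate; 8 tyrosol (4-(2-hydroxyethyl)phenol, 3 equiv)
Product: 9 Basalethanolide A, 2-(4-hydroxyphenyl)ethyl dotriacontanoate
Conditions: Novozym 435 (immobilised Candida antarctica lipase B), toluene/2-methyl-2-butanol 1:1, 5 Å MS, 65 °C, 48 h; filter, wash out excess 8 with water, recrystallise
Reagents that add atoms: none
Why: Lipase-catalysed transesterification through a serine acyl-enzyme acylates only the primary aliphatic hydroxyl of 8 and leaves the phenol free, and is driven by sequestering the ethanol; no stereocentre is involved.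

**Compound list**
1 | 1-triacontanol | CCCCCCCCCCCCCCCCCCCCCCCCCCCCCCO | starting material
2 | 1-bromotriacontane | CCCCCCCCCCCCCCCCCCCCCCCCCCCCCCBr | intermediate
3 | B-methoxy-9-borabicyclo[3.3.1]nonane (B-methoxy-9-BBN) | COB1C2CCCC1CCC2 | starting material
4 | ethyl bromoacetate | CCOC(=O)CBr | starting material
5 | triacontylmagnesium bromide | CCCCCCCCCCCCCCCCCCCCCCCCCCCCCC[Mg]Br | intermediate
6 | B-triacontyl-9-BBN (9-triacontyl-9-borabicyclo[3.3.1]nonane) | CCCCCCCCCCCCCCCCCCCCCCCCCCCCCCB1C2CCCC1CCC2 | intermediate
7 | ethyl dotriacontanoate | CCCCCCCCCCCCCCCCCCCCCCCCCCCCCCCC(=O)OCC | intermediate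
8 | tyrosol (4-(2-hydroxyethyl)phenol) | OCCc1ccc(O)cc1 | starting material
9 | Basalethanolide A, 2-(4-hydroxyphenyl)ethyl dotriacontanoate (achiral) | CCCCCCCCCCCCCCCCCCCCCCCCCCCCCCCC(=O)OCCc1ccc(O)cc1 | target

**Step count and risks**
Total step count: 3. Longest linear sequence: 3 (1 → 2 → 7 → 9).

The three steps most likely to fail:

Step 2 carries the most risk. The hazards are Wurtz dimerisation while the C30 Grignard reagent forms, residual magnesium alkoxide consuming the base, and poor solubility of the C30 borane at 0 °C. The fallback sets out from 2 and comes back at 7, and still brings in C2 as a carbon of reversed polarity. The sodium salt of commercial ethyl 1,3-dithiane-2-carboxylate (CCOC(=O)C1SCCCS1; NaH, DMF/toluene, 60 °C), a masked glyoxylate acyl anion, is alkylated with 2 to give ethyl 2-triacontyl-1,3-dithiane-2-carboxylate F1. Desulfurisation of F1 with Raney Ni in refluxing EtOH/THF then gives 7.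

Step 3 is next. The C32 acyl donor may turn over slowly in the enzyme or stay poorly dissolved. The fallback sets out from 7 and comes back at 9. Saponification (KOH, EtOH/toluene, reflux; then aq HCl) gives dotriacontanoic acid F2. F2 is coupled with 8 under Mitsunobu conditions (PPh3, DIAD, THF/toluene, 45 °C); this activates the primary alcohol instead of the acyl group, and the far more acidic carboxylic acid outcompetes the phenol as the nucleophile.

Step 1 is the least risky. The waxy melt may convert incompletely or give some ditriacontyl ether. The fallback sets out from 1 and comes back at 2. Sulfonylation (MsCl, Et3N, CH2Cl2/THF, 40 °C) gives triacontyl methanesulfonate F3. Displacement with LiBr in refluxing THF/acetone then gives 2.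

Further compounds
F1 | step 2 | ethyl 2-triacontyl-1,3-dithiane-2-carboxylate | CCCCCCCCCCCCCCCCCCCCCCCCCCCCCCC1(SCCCS1)C(=O)OCC
F2 | step 3 | dotriacontanoic acid | CCCCCCCCCCCCCCCCCCCCCCCCCCCCCCCC(=O)O
F3 | step 1 | triacontyl methanesulfonate | CCCCCCCCCCCCCCCCCCCCCCCCCCCCCCOS(C)(=O)=O
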